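**Plan**

- Retrosynthesis: the pyranone ring is contracted by joining C2 to C4 (flavanone numbering), which gives a cyclopropanol fused to a dihydrobenzofuran. The cyclopropane CH2 (the later C3) is then removed to leave a flat 3-silyloxy-2-phenylbenzofuran. The aryl–geranyl bond is cut to an aryllithium and geranyl bromide, and the furanone is cut at C3–C3a (Friedel–Crafts) and O1–C2 (Williamson).
- Forward: aryl ether → benzofuran-3-one (five-membered O-ring) → aromatic bis-silyloxybenzofuran → dearomative enantioselective cyclopropanation (three-membered ring) → C-geranylation on a bicycle that has neither carbonyl nor olefin → fluoride-triggered scission of the ring-fusion bond, which merges the five- and three-membered rings into the six-membered pyranone and frees the 5-OH.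
- Enabling feature: C2 of the target is both benzylic and bonded to O1, and C4 carries oxygen. In the 2-oxabicyclo[3.1.0]hexane precursor the C2–C4 bond is therefore the one cyclopropane bond that the C4 alkoxide can break with charge landing on a stabilised carbon.
- Stereochemistry: C2 comes from ligand-controlled face selection in the cyclopropanation, giving (1aR,6bR), and is passed on with inversion in the ring-opening protonation. The 2E olefin arrives intact with geranyl bromide.

Key step: step 7

Assumption: the alkoxide-triggered cyclopropanol opening protonates the benzylic carbon from the backside (inversion), as is the rule for base-induced homoketonisation; the cyclopropane configuration is chosen on that basis.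

**Route**

Step 1
Reactants: 1 3,5-dimethoxyphenol; 2 methyl 2-bromo-2-phenylacetate (racemic)
Product: 4 2-(3,5-dimethoxyphenoxy)-2-phenylacetic acid (racemic), via methyl ester 3 (not isolated)
Conditions: K2CO3, DMF, rt; then aq. NaOH, 50 °C; HCl work-up
Reagents that add atoms: sodium hydroxide, [Na+].[OH-]
Why: Williamson ether synthesis (phenoxide SN2 on the activated benzylic α-bromo ester) followed by saponification in the same flask; the stereocentre is racemic and is erased later by enolisation.

Step 2
Reactants: 4 2-(3,5-dimethoxyphenoxy)-2-phenylacetic acid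
Product: 5 4,6-dimethoxy-2-phenyl-1-benzofuran-3(2H)-one (racemic, C2 labile; handled under argon)
Conditions: TFAA, CH2Cl2, 0 °C → rt; aq. NaHCO3
Reagents that add atoms: none
Why: Intramolecular Friedel–Crafts acylation through the mixed trifluoroacetic anhydride onto the phloroglucinol-type ring, whose two ortho positions are equivalent, so only one five-membered ring closure is possible.

Step 3
Reactants: 5 4,6-dimethoxy-2-phenyl-1-benzofuran-3(2H)-one
Product: 6 4-hydroxy-6-methoxy-2-phenyl-1-benzofuran-3(2H)-one (racemic, C2 labile)
Conditions: BCl3 (1.5 equiv), CH2Cl2, −78 → 0 °C; aqueous work-up, under argon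
Reagents that add atoms: none
Why: Chelation-controlled aryl methyl ether cleavage, in which BCl3 bridges the C3 carbonyl and the peri 4-methoxy oxygen so that only this methyl group is lost and the 6-methoxy group stays.

Step 4
Reactants: 6 4-hydroxy-6-methoxy-2-phenyl-1-benzofuran-3(2H)-one
Product: 7 3,4-bis[(tert-butyldimethylsilyl)oxy]-6-methoxy-2-phenyl-1-benzofuran
Conditions: TBSOTf (2.4 equiv), Et3N (3 equiv), CH2Cl2, 0 °C
Reagents that add atoms: tert-butyldimethylsilyl trifluoromethanesulfonate (TBSOTf), CC(C)(C)[Si](C)(C)OS(=O)(=O)C(F)(F)F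
Why: Silyl triflate/amine silylation of the phenol and of the ketone enol, the latter driven by aromatisation to the benzofuran; no stereocentre remains.

Step 5
Reactants: 7 3,4-bis[(tert-butyldimethylsilyl)oxy]-6-methoxy-2-phenyl-1-benzofuran
Product: 8 (1aR,6bR)-6,6b-bis[(tert-butyldimethylsilyl)oxy]-4-methoxy-1a-phenyl-1a,6b-dihydro-1H-cyclopropa[b][1]benzofuran (cis-fused; CH2 bridges the former furan C2 and C3)
Conditions: Et2Zn, CH2I2, N-Boc-Val-Pro-OMe (1.25 equiv; L,L or D,D series, whichever gives the drawn configuration), CH2Cl2, −40 → 0 °C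
Reagents that add atoms: diiodomethane, ICI
Why: Proposed new method: the (iodomethyl)zinc species bound to the chiral dipeptide should transfer CH2 in a concerted syn fashion to the furan C2=C3 bond, the most electron-rich π bond of 7 (a silyl enol ether next to a trioxygenated arene) in the weakly aromatic furan ring, so dearomatisation costs little; both stereocentres form at once, cis fusion is enforced by the ring, and the face is set by the ligand (the enantiomer that gives (1aR,6bR)-8 is chosen by a pilot run). The closest known reaction type is the enantioselective Simmons–Smith cyclopropanation of aryl ketone silyl enol ethers and trisubstituted aryl olefins with the same zinc–dipeptide reagent.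

Step 6
Reactants: 8 the (1aR,6bR)-cyclopropane; 9 geranyl bromide [(2E)-1-bromo-3,7-dimethylocta-2,6-diene]
Product: 11 (1aR,6bR)-6,6b-bis[(tert-butyldimethylsilyl)oxy]-3-[(2E)-3,7-dimethylocta-2,6-dien-1-yl]-4-methoxy-1a-phenyl-1a,6b-dihydro-1H-cyclopropa[b][1]benzofuran, via aryllithium 10 (not isolated)
Conditions: s-BuLi, TMEDA, THF, −78 °C; CuBr·SMe2 (10 mol %), then 9, −78 → 0 °C
Reagents that add atoms: none
Why: Directed ortho-metalation at the C–H flanked by the ring oxygen and the methoxy group (the other C–H is shielded by OTBS), then copper-catalysed SN2 allylation with geranyl bromide, which keeps the 2E geometry, on a substrate that at this stage has no carbonyl group and no olefin.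

Step 7
Reactants: 11 the geranylated (1aR,6bR)-bis-silyloxy cyclopropane
Product: 13 (2S)-8-[(2E)-3,7-dimethylocta-2,6-dien-1-yl]-5-hydroxy-7-methoxy-2-phenyl-2,3-dihydro-4H-chromen-4-one, via cyclopropane-6,6b-diol 12 (not isolated)
Conditions: TBAF (2.5 equiv), MeOH (5 equiv), THF, −40 → 0 °C; then AcOH quench in the cold
Reagents that add atoms: none
Why: Proposed new method: fluoride removes both silyl groups, and the tertiary cyclopropanolate at C6b should push its electrons into the ring-fusion bond C1a–C6b, which breaks because the developing charge on C1a is benzylic and inductively stabilised by O2, whereas cleavage towards the primary C1 has no such help; the C4 carbonyl forms as methanol protonates C1a from the side opposite to the departing carbon. The closest known reaction type is the base-induced homoketonisation of 2-arylcyclopropanols, which cleaves towards the benzylic carbon with inversion, combined with fluoride-triggered opening of siloxycyclopropanes. No ring is closed: the six-membered pyranone arises when the bond shared by the five-membered dihydrofuran ring and the cyclopropane is cut, so that the former cyclopropane CH2 becomes C3. The one stereocentre of the product, C2, is controlled by the configuration of C1a in 11 and the backside (SE2, inversion) protonation, so that (1aR,6bR) should give 2S, while the C6b centre disappears into the carbonyl. The step needs scission of one specific bond out of three, secured by the phenyl group and O2 on C1a, and it needs the flavanone to survive the base, for which the 5-phenoxide formed in the same step lowers the acidity at C3 and the cold acid quench should stop retro-oxa-Michael opening to the chalcone.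

**Compound list**

1 | 3,5-dimethoxyphenol | COc1cc(O)cc(OC)c1 | starting material
2 | methyl 2-bromo-2-phenylacetate (racemic) | COC(=O)C(Br)c1ccccc1 | starting material
3 | methyl 2-(3,5-dimethoxyphenoxy)-2-phenylacetate (racemic, not isolated) | COC(=O)C(Oc1cc(OC)cc(OC)c1)c1ccccc1 | intermediate
4 | 2-(3,5-dimethoxyphenoxy)-2-phenylacetic acid (racemic) | OC(=O)C(Oc1cc(OC)cc(OC)c1)c1ccccc1 | intermediate
5 | 4,6-dimethoxy-2-phenyl-1-benzofuran-3(2H)-one (racemic) | COc1cc(OC)c2c(c1)OC(c1ccccc1)C2=O | intermediate
6 | 4-hydroxy-6-methoxy-2-phenyl-1-benzofuran-3(2H)-one (racemic) | COc1cc(O)c2c(c1)OC(c1ccccc1)C2=O | intermediate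
7 | 3,4-bis[(tert-butyldimethylsilyl)oxy]-6-methoxy-2-phenyl-1-benzofuran | COc1cc(O[Si](C)(C)C(C)(C)C)c2c(O[Si](C)(C)C(C)(C)C)c(-c3ccccc3)oc2c1 | intermediate
8 | (1aR,6bR)-6,6b-bis[(tert-butyldimethylsilyl)oxy]-4-methoxy-1a-phenyl-1a,6b-dihydro-1H-cyclopropa[b][1]benzofuran | COc1cc(O[Si](C)(C)C(C)(C)C)c2c(c1)O[C@@]3(c4ccccc4)C[C@@]23O[Si](C)(C)C(C)(C)C | intermediate
9 | geranyl bromide, (2E)-1-bromo-3,7-dimethylocta-2,6-diene | CC(C)=CCC/C(C)=C/CBr | starting material
10 | 3-lithio derivative of 8 (aryllithium between ring O and OMe, not isolated) | COc1cc(O[Si](C)(C)C(C)(C)C)c2c(c1[Li])O[C@@]3(c4ccccc4)C[C@@]23O[Si](C)(C)C(C)(C)C | intermediate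
11 | (1aR,6bR)-6,6b-bis[(tert-butyldimethylsilyl)oxy]-3-[(2E)-3,7-dimethylocta-2,6-dien-1-yl]-4-methoxy-1a-phenyl-1a,6b-dihydro-1H-cyclopropa[b][1]benzofuran | COc1cc(O[Si](C)(C)C(C)(C)C)c2c(c1C/C=C(\C)CCC=C(C)C)O[C@@]3(c4ccccc4)C[C@@]23O[Si](C)(C)C(C)(C)C | intermediate
12 | (1aR,6bR)-3-[(2E)-3,7-dimethylocta-2,6-dien-1-yl]-4-methoxy-1a-phenyl-1a,6b-dihydro-1H-cyclopropa[b][1]benzofuran-6,6b-diol (formed as its anion, not isolated) | COc1cc(O)c2c(c1C/C=C(\C)CCC=C(C)C)O[C@@]3(c4ccccc4)C[C@@]23O | intermediate
13 | (2S)-8-[(2E)-3,7-dimethylocta-2,6-dien-1-yl]-5-hydroxy-7-methoxy-2-phenyl-2,3-dihydro-4H-chromen-4-one | COc1cc(O)c2c(c1C/C=C(\C)CCC=C(C)C)O[C@H](c1ccccc1)CC2=O | target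

**Totals**

Total step count: 7. Longest linear sequence: 7 steps (from 3,5-dimethoxyphenol).

**Steps most likely to fail**

Step 7. The process at risk is erosion of configuration at C2, either because protonation is not fully backside or because the flavanone opens reversibly to the chalcone in the basic medium before the quench. Fallback: setting out from 11, the opening is run as above and the scalemic product, 13 mixed with (2R)-8-[(2E)-3,7-dimethylocta-2,6-dien-1-yl]-5-hydroxy-7-methoxy-2-phenyl-2,3-dihydro-4H-chromen-4-one F1, is put through a kinetic resolution by asymmetric transfer hydrogenation (Rh(III)–TsDPEN catalyst, HCO2H/Et3N), a known reaction type for racemic flavanones. The catalyst antipode matched to the 2R ketone should reduce it to the cis-alcohol (2R,4R)-8-[(2E)-3,7-dimethylocta-2,6-dien-1-yl]-7-methoxy-2-phenyl-3,4-dihydro-2H-chromene-4,5-diol F2, which is removed by chromatography; the route comes back at 13.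

Step 5. The process at risk is poor facial selectivity, or sluggish methylene transfer to the tetrasubstituted enol ether inside the aromatic furan ring. Fallback: setting out from 7, cyclopropanation with the achiral, more electrophilic zinc carbenoid (Et2Zn, CH2I2, CF3CO2H, CH2Cl2, 0 °C) should give racemic cis-fused 6,6b-bis[(tert-butyldimethylsilyl)oxy]-4-methoxy-1a-phenyl-1a,6b-dihydro-1H-cyclopropa[b][1]benzofuran F3. Preparative chromatography on a chiral stationary phase separates 8 from its (1aS,6bS)-enantiomer F4, and the route comes back at 8.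

Step 6. The process at risk is metalation at the wrong C–H (next to OTBS, with silyl migration to carbon) or incomplete metalation. Fallback: setting out from 8, electrophilic bromination with NBS (CH2Cl2, −78 °C) is expected at the less hindered position between the ring oxygen and the methoxy group and should give (1aR,6bR)-3-bromo-6,6b-bis[(tert-butyldimethylsilyl)oxy]-4-methoxy-1a-phenyl-1a,6b-dihydro-1H-cyclopropa[b][1]benzofuran F5. Bromine–lithium exchange (t-BuLi, 2 equiv, THF, −78 °C) followed by CuBr·SMe2 (cat.) and geranyl bromide 9 then gives 11, where the route is rejoined.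

**Further compounds**

F1 | step 7 | (2R)-8-[(2E)-3,7-dimethylocta-2,6-dien-1-yl]-5-hydroxy-7-methoxy-2-phenyl-2,3-dihydro-4H-chromen-4-one | COc1cc(O)c2c(c1C/C=C(\C)CCC=C(C)C)O[C@@H](c1ccccc1)CC2=O
F2 | step 7 | (2R,4R)-8-[(2E)-3,7-dimethylocta-2,6-dien-1-yl]-7-methoxy-2-phenyl-3,4-dihydro-2H-chromene-4,5-diol | COc1cc(O)c2c(c1C/C=C(\C)CCC=C(C)C)O[C@@H](c1ccccc1)C[C@H]2O
F3 | step 5 | racemic cis-fused 6,6b-bis[(tert-butyldimethylsilyl)oxy]-4-methoxy-1a-phenyl-1a,6b-dihydro-1H-cyclopropa[b][1]benzofuran | COc1cc(O[Si](C)(C)C(C)(C)C)c2c(c1)OC3(c4ccccc4)CC23O[Si](C)(C)C(C)(C)C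
F4 | step 5 | (1aS,6bS)-6,6b-bis[(tert-butyldimethylsilyl)oxy]-4-methoxy-1a-phenyl-1a,6b-dihydro-1H-cyclopropa[b][1]benzofuran | COc1cc(O[Si](C)(C)C(C)(C)C)c2c(c1)O[C@]3(c4ccccc4)C[C@]23O[Si](C)(C)C(C)(C)C
F5 | step 6 | (1aR,6bR)-3-bromo-6,6b-bis[(tert-butyldimethylsilyl)oxy]-4-methoxy-1a-phenyl-1a,6b-dihydro-1H-cyclopropa[b][1]benzofuran | COc1cc(O[Si](C)(C)C(C)(C)C)c2c(c1Br)O[C@@]3(c4ccccc4)C[C@@]23O[Si](C)(C)C(C)(C)C
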